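The pendant benzene ring carries a free phenol at C3' next to the CH2CH2CO2Me chain at C4'. This ortho pair is the hydrolysed form of a 2,2-dimethoxychroman. Cutting the chroman C3–C4 and O1–C2 bonds together leads to an ortho-quinone methide and 1,1-dimethoxyethene. One [4+2] cycloaddition therefore adds both chain carbons at the ester oxidation level and spares the coumarin C3=C4 bond from any reduction. The precursor is the 3-aryloxy-6-methoxycoumarin with a hydroxymethyl group at C4' and both phenols (O-3', O-7) masked as tert-butyl carbonates. No acidic phenol or water then meets the ketene acetal, and base-induced carbonate migration releases the quinone methide at low temperature.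

Key step: step 9

Remark: the target has no stereocentre and no stereogenic double bond, so no stereodescriptor is needed. The compounds marked as starting materials in the list are assumed to be purchasable.

Step 1
Reactants: 1 2,4-dihydroxy-5-methoxybenzaldehyde
Product: 2 4-(allyloxy)-2-hydroxy-5-methoxybenzaldehyde
Conditions: allyl bromide (1.05 equiv), KHCO3, DMF, 50 °C
Reagents that add atoms: allyl bromide, C=CCBr
Why: Williamson etherification should be selective for O-4, because this phenol para to the formyl group is the more acidic one, whereas the O-2 phenol is held in a hydrogen bond to the aldehyde and is not deprotonated by the weak base.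

Step 2
Reactants: 2 4-(allyloxy)-2-hydroxy-5-methoxybenzaldehyde; 3 N-acetylglycine
Product: 5 N-[7-(allyloxy)-6-methoxy-2-oxo-2H-chromen-3-yl]acetamide, via 2-methyl-1,3-oxazol-5(4H)-one 4 (not isolated)
Conditions: Ac2O, NaOAc, 120 °C
Reagents that add atoms: none
Why: In this Erlenmeyer–Plöchl condensation acetic anhydride cyclises 3 to azlactone 4, its active methylene condenses with the aldehyde of 2, and the neighbouring phenol oxygen opens the azlactone carbonyl to close the coumarin lactone, at a temperature well below that of an aryl allyl ether Claisen rearrangement.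

Step 3
Reactants: 5 N-[7-(allyloxy)-6-methoxy-2-oxo-2H-chromen-3-yl]acetamide
Product: 7 7-(allyloxy)-3-hydroxy-6-methoxy-2H-chromen-2-one, via 7-(allyloxy)-3-amino-6-methoxy-2H-chromen-2-one 6 (not isolated)
Conditions: 3 M aq HCl, 1,4-dioxane, reflux, N2
Reagents that add atoms: water, O
Why: Acid hydrolysis of the enamide frees enamine 6, whose imine tautomer is hydrolysed to the alpha-keto lactone that rests as enol 7, a standard conversion of 3-acetamidocoumarins that aryl allyl and aryl methyl ethers tolerate.

Step 4
Reactants: 8 4-fluoro-2-hydroxybenzaldehyde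
Product: 9 2-(allyloxy)-4-fluorobenzaldehyde
Conditions: allyl bromide, K2CO3, DMF, rt to 50 °C
Reagents that add atoms: allyl bromide, C=CCBr
Why: Williamson etherification masks the phenol, whose phenoxide would otherwise deactivate the ring towards the nucleophilic substitution of step 5.

Step 5
Reactants: 7 7-(allyloxy)-3-hydroxy-6-methoxy-2H-chromen-2-one; 9 2-(allyloxy)-4-fluorobenzaldehyde
Product: 10 2-(allyloxy)-4-{[7-(allyloxy)-6-methoxy-2-oxo-2H-chromen-3-yl]oxy}benzaldehyde
Conditions: K2CO3, DMSO, 100 °C, N2
Reagents that add atoms: none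
Why: In this nucleophilic aromatic substitution by addition–elimination the oxygen of the potassium enolate of 7, comparable in basicity to an electron-poor phenoxide, attacks C4 of 9, where the para formyl group stabilises the Meisenheimer adduct and fluoride is the best leaving group.

Step 6
Reactants: 10 2-(allyloxy)-4-{[7-(allyloxy)-6-methoxy-2-oxo-2H-chromen-3-yl]oxy}benzaldehyde
Product: 11 2-hydroxy-4-[(7-hydroxy-6-methoxy-2-oxo-2H-chromen-3-yl)oxy]benzaldehyde
Conditions: Pd(PPh3)4 (5 mol %), morpholine, THF, rt; dilute acid wash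
Reagents that add atoms: none
Why: In this Tsuji–Trost type allyl transfer zerovalent palladium ionises both aryl allyl ethers to pi-allyl complexes that morpholine intercepts, while aldehyde, lactone and methyl ether are left untouched.

Step 7
Reactants: 11 2-hydroxy-4-[(7-hydroxy-6-methoxy-2-oxo-2H-chromen-3-yl)oxy]benzaldehyde
Product: 12 tert-butyl 3-{3-[(tert-butoxycarbonyl)oxy]-4-formylphenoxy}-6-methoxy-2-oxo-2H-chromen-7-yl carbonate
Conditions: Boc2O (2.4 equiv), iPr2NEt, DMAP (cat.), CH2Cl2, 0 °C to rt
Reagents that add atoms: di-tert-butyl dicarbonate, CC(C)(C)OC(=O)OC(=O)OC(C)(C)C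
Why: DMAP-catalysed O-acylation converts both phenols into aryl tert-butyl carbonates, the one at O-3' serving later as the trigger and the one at O-7 as an acid-labile spectator mask.

Step 8
Reactants: 12 tert-butyl 3-{3-[(tert-butoxycarbonyl)oxy]-4-formylphenoxy}-6-methoxy-2-oxo-2H-chromen-7-yl carbonate
Product: 13 tert-butyl 3-{3-[(tert-butoxycarbonyl)oxy]-4-(hydroxymethyl)phenoxy}-6-methoxy-2-oxo-2H-chromen-7-yl carbonate
Conditions: BH3·THF (1 equiv), THF, 0 °C; MeOH quench, pH 7 buffer
Reagents that add atoms: none
Why: Chemoselective aldehyde reduction with the electrophilic hydride borane gives a neutral borate ester instead of a free alkoxide, so the ortho carbonate should not migrate prematurely, and at 0 °C the aldehyde reacts far faster than lactone, carbonates or the trisubstituted C3=C4 bond.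

Step 9
Reactants: 13 tert-butyl 3-{3-[(tert-butoxycarbonyl)oxy]-4-(hydroxymethyl)phenoxy}-6-methoxy-2-oxo-2H-chromen-7-yl carbonate; 14 1,1-dimethoxyethene
Product: 17 tert-butyl 3-[(2,2-dimethoxy-3,4-dihydro-2H-chromen-7-yl)oxy]-6-methoxy-2-oxo-2H-chromen-7-yl carbonate, via chloromagnesium phenoxide of the migrated benzylic carbonate 15 (not isolated), via ortho-quinone methide 16 (not isolated)
Conditions: 14 (8 equiv), t-BuMgCl (1.05 equiv), THF–toluene, −78 °C to rt; pH 7 buffer quench, Et3N-deactivated silica
Reagents that add atoms: none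
Why: t-BuMgCl deprotonates the benzylic alcohol of 13, the alkoxide takes over the neighbouring Boc group through a six-membered tetrahedral intermediate to give phenoxide 15, and on warming the magnesium phenoxide expels tert-butyl carbonate (then CO2 and tert-butoxide) to release ortho-quinone methide 16, an electron-poor 1-oxadiene. Excess 14 traps 16 in an inverse-electron-demand hetero-Diels–Alder reaction, the established behaviour of ortho-quinone methides towards enol ethers and ketene acetals, and anionic release from ortho-carbonate benzyl alcohols is an established way to generate them. The dihydropyran ring of the chroman closes by an intermolecular, concerted but asynchronous [4+2] addition that forms C3–C4 and O1–C2 and restores the benzene ring; in the stepwise limit it is a Michael addition followed by 6-exo-trig collapse of the phenoxide on the dimethoxycarbenium ion. No stereocentre is formed. Regioselectivity is required and follows from polarity, since the nucleophilic CH2 terminus of 14 matches only the electrophilic exocyclic methylene of 16, while cross-addition is favoured over self-condensation by the excess of the very nucleophilic alkene, by the slow release of 16 and by the C1' aryloxy group, which is in vinylogous conjugation with the quinone methide carbonyl and tempers it. The medium is aprotic and basic, so neither 14 nor ortho ester 17 meets acid or water, and only the carbonate next to the alkoxide can migrate, which leaves the O-7 carbonate in place.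

Step 10
Reactants: 17 tert-butyl 3-[(2,2-dimethoxy-3,4-dihydro-2H-chromen-7-yl)oxy]-6-methoxy-2-oxo-2H-chromen-7-yl carbonate
Product: 19 methyl 3-{2-hydroxy-4-[(7-hydroxy-6-methoxy-2-oxo-2H-chromen-3-yl)oxy]phenyl}propanoate, via 7-O-Boc methyl ester 18 (not isolated)
Conditions: HCl (2 M in MeOH), H2O (3 equiv), 0 °C to 40 °C; neutralise before concentration
Reagents that add atoms: water, O
Why: Acid-catalysed ortho ester hydrolysis (loss of methanol, addition of water, expulsion of the phenol as the best leaving group) opens the chroman to methyl ester 18, any dihydrocoumarin being re-opened by the methanol solvent, and the same acid then cleaves the aryl tert-butyl carbonate by loss of the tert-butyl cation and decarboxylation, while the coumarin lactone is stable to acid.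

Compound list
1 | 2,4-dihydroxy-5-methoxybenzaldehyde | COc1cc(C=O)c(O)cc1O | starting material
2 | 4-(allyloxy)-2-hydroxy-5-methoxybenzaldehyde | C=CCOc1cc(O)c(C=O)cc1OC | intermediate
3 | N-acetylglycine | CC(=O)NCC(=O)O | starting material
4 | 2-methyl-1,3-oxazol-5(4H)-one (not isolated) | CC1=NCC(=O)O1 | intermediate
5 | N-[7-(allyloxy)-6-methoxy-2-oxo-2H-chromen-3-yl]acetamide | CC(=O)Nc1cc2cc(OC)c(OCC=C)cc2oc1=O | intermediate
6 | 7-(allyloxy)-3-amino-6-methoxy-2H-chromen-2-one (not isolated) | Nc1cc2cc(OC)c(OCC=C)cc2oc1=O | intermediate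
7 | 7-(allyloxy)-3-hydroxy-6-methoxy-2H-chromen-2-one | Oc1cc2cc(OC)c(OCC=C)cc2oc1=O | intermediate
8 | 4-fluoro-2-hydroxybenzaldehyde | O=Cc1ccc(F)cc1O | starting material
9 | 2-(allyloxy)-4-fluorobenzaldehyde | C=CCOc1cc(F)ccc1C=O | intermediate
10 | 2-(allyloxy)-4-{[7-(allyloxy)-6-methoxy-2-oxo-2H-chromen-3-yl]oxy}benzaldehyde | C=CCOc1cc(Oc2cc3cc(OC)c(OCC=C)cc3oc2=O)ccc1C=O | intermediate
11 | 2-hydroxy-4-[(7-hydroxy-6-methoxy-2-oxo-2H-chromen-3-yl)oxy]benzaldehyde | COc1cc2cc(Oc3ccc(C=O)c(O)c3)c(=O)oc2cc1O | intermediate
12 | tert-butyl 3-{3-[(tert-butoxycarbonyl)oxy]-4-formylphenoxy}-6-methoxy-2-oxo-2H-chromen-7-yl carbonate | COc1cc2cc(Oc3ccc(C=O)c(OC(=O)OC(C)(C)C)c3)c(=O)oc2cc1OC(=O)OC(C)(C)C | intermediate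
13 | tert-butyl 3-{3-[(tert-butoxycarbonyl)oxy]-4-(hydroxymethyl)phenoxy}-6-methoxy-2-oxo-2H-chromen-7-yl carbonate (key-step precursor) | COc1cc2cc(Oc3ccc(CO)c(OC(=O)OC(C)(C)C)c3)c(=O)oc2cc1OC(=O)OC(C)(C)C | intermediate
14 | 1,1-dimethoxyethene | C=C(OC)OC | starting material
15 | chloromagnesium 2-{[(tert-butoxycarbonyl)oxy]methyl}-5-({7-[(tert-butoxycarbonyl)oxy]-6-methoxy-2-oxo-2H-chromen-3-yl}oxy)phenoxide (not isolated) | COc1cc2cc(Oc3ccc(COC(=O)OC(C)(C)C)c([O-])c3)c(=O)oc2cc1OC(=O)OC(C)(C)C.[Mg+2].[Cl-] | intermediate
16 | tert-butyl 6-methoxy-3-[(4-methylidene-3-oxocyclohexa-1,5-dien-1-yl)oxy]-2-oxo-2H-chromen-7-yl carbonate (ortho-quinone methide, not isolated) | C=C1C=CC(Oc2cc3cc(OC)c(OC(=O)OC(C)(C)C)cc3oc2=O)=CC1=O | intermediate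
17 | tert-butyl 3-[(2,2-dimethoxy-3,4-dihydro-2H-chromen-7-yl)oxy]-6-methoxy-2-oxo-2H-chromen-7-yl carbonate (key-step product) | COc1cc2cc(Oc3ccc4CCC(OC)(OC)Oc4c3)c(=O)oc2cc1OC(=O)OC(C)(C)C | intermediate
18 | methyl 3-[4-({7-[(tert-butoxycarbonyl)oxy]-6-methoxy-2-oxo-2H-chromen-3-yl}oxy)-2-hydroxyphenyl]propanoate (not isolated) | COC(=O)CCc1ccc(Oc2cc3cc(OC)c(OC(=O)OC(C)(C)C)cc3oc2=O)cc1O | intermediate
19 | methyl 3-{2-hydroxy-4-[(7-hydroxy-6-methoxy-2-oxo-2H-chromen-3-yl)oxy]phenyl}propanoate | COC(=O)CCc1ccc(Oc2cc3cc(OC)c(O)cc3oc2=O)cc1O | target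

Total step count: 10
Longest linear sequence: 9 steps (steps 1, 2, 3, 5, 6, 7, 8, 9, 10)

Steps most likely to fail

1. Step 9.
- **Risk:** The quinone methide may self-condense or be captured by tert-butoxide faster than it undergoes cycloaddition. The O-7 carbonate may be lost by alkoxide exchange. The ortho ester may also hydrolyse or lactonise during isolation.
- **Fallback:** It sets out from 11, comes back at 19 and gives up the cycloaddition. Wittig olefination of 11 with methyl (triphenylphosphoranylidene)acetate in toluene at 60 °C should give methyl (E)-3-{2-hydroxy-4-[(7-hydroxy-6-methoxy-2-oxo-2H-chromen-3-yl)oxy]phenyl}prop-2-enoate F1. Homogeneous hydrogenation with RhCl(PPh3)3 and H2 in toluene–EtOH should then saturate the disubstituted cinnamate double bond. The trisubstituted, oxygen-bearing coumarin C3=C4 bond should be left alone, which gives 19 directly.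

2. Step 5.
- **Risk:** Displacement may be sluggish because the enolate is a weak nucleophile. The ambident enolate may attack the aldehyde through C4. The coumarin may degrade under base at the temperature required.
- **Fallback:** It sets out from 2, comes back at 10, and builds the aryl ether before the coumarin ring.
  - Purchased 2,4-dihydroxybenzaldehyde is alkylated at O-4 with tert-butyl bromoacetate (KHCO3, DMF) to tert-butyl 2-(4-formyl-3-hydroxyphenoxy)acetate F2.
  - Allylation at O-2 (allyl bromide, K2CO3) gives tert-butyl 2-[3-(allyloxy)-4-formylphenoxy]acetate F3.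
  - CF3CO2H then frees 2-[3-(allyloxy)-4-formylphenoxy]acetic acid F4.
  - Esterification of F4 with the phenol of 2 (EDC, DMAP) gives 5-(allyloxy)-2-formyl-4-methoxyphenyl 2-[3-(allyloxy)-4-formylphenoxy]acetate F5.
  - DBU closes the activated OCH2 carbon of F5 onto the adjacent formyl group. This is an intramolecular Knoevenagel-type aldol condensation, the ester variant of the Perkin coumarin synthesis. Dehydration gives 10, and steps 2 to 5 become unnecessary.

3. Step 8.
- **Risk:** The carbonate may migrate prematurely during reduction, and the quinone methide so released may be over-reduced to a methyl arene. Borane may also attack the lactone or the C3=C4 bond.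
- **Fallback:** It sets out from 10, comes back at 13, and reduces before the carbonates are present.
  - NaBH4 in THF–MeOH at 0 °C should give 7-(allyloxy)-3-[3-(allyloxy)-4-(hydroxymethyl)phenoxy]-6-methoxy-2H-chromen-2-one F6.
  - Pd(PPh3)4 with morpholine removes both allyl groups to give 7-hydroxy-3-[3-hydroxy-4-(hydroxymethyl)phenoxy]-6-methoxy-2H-chromen-2-one F7.
  - Boc2O (2 equiv) with iPr2NEt and no DMAP acylates the two phenols in preference to the primary alcohol, giving 13.

Further compounds
F1 | step 9 | methyl (E)-3-{2-hydroxy-4-[(7-hydroxy-6-methoxy-2-oxo-2H-chromen-3-yl)oxy]phenyl}prop-2-enoate | COC(=O)/C=C/c1ccc(Oc2cc3cc(OC)c(O)cc3oc2=O)cc1O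
F2 | step 5 | tert-butyl 2-(4-formyl-3-hydroxyphenoxy)acetate | CC(C)(C)OC(=O)COc1ccc(C=O)c(O)c1
F3 | step 5 | tert-butyl 2-[3-(allyloxy)-4-formylphenoxy]acetate | CC(C)(C)OC(=O)COc1ccc(C=O)c(OCC=C)c1
F4 | step 5 | 2-[3-(allyloxy)-4-formylphenoxy]acetic acid | OC(=O)COc1ccc(C=O)c(OCC=C)c1
F5 | step 5 | 5-(allyloxy)-2-formyl-4-methoxyphenyl 2-[3-(allyloxy)-4-formylphenoxy]acetate | C=CCOc1cc(OC(=O)COc2ccc(C=O)c(OCC=C)c2)c(C=O)cc1OC
F6 | step 8 | 7-(allyloxy)-3-[3-(allyloxy)-4-(hydroxymethyl)phenoxy]-6-methoxy-2H-chromen-2-one | C=CCOc1cc(Oc2cc3cc(OC)c(OCC=C)cc3oc2=O)ccc1CO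
F7 | step 8 | 7-hydroxy-3-[3-hydroxy-4-(hydroxymethyl)phenoxy]-6-methoxy-2H-chromen-2-one | COc1cc2cc(Oc3ccc(CO)c(O)c3)c(=O)oc2cc1O
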